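(The data stem from a simulated flask with constants of no real substance, and the scatter is random.)

In early times the noon flask looks like plain consumption of two nearly equal charges, and that is where two chemists part.

in all of them: starting material 0.54 M; reagent 0.513 M
- noon: catalyst 0.59 mM; the very flask that is asked about, followed so far
- dawn: catalyst 1.2 mM; run made earlier
- flask: catalyst 0.59 mM; time 20 h

| run | time / h | product / % |
|---|---|---|
| noon | 1.00 | 14 |
| noon | 2.00 | 26 |
| noon | 5.00 | 40 |
| noon | 12.0 | 48 |
| dawn | 0.333 | 12 |
| dawn | 1.00 | 28 |
| dawn | 2.00 | 38 |
| dawn | 3.00 | 44 |

(scatter of a reading: 2 percentage points)

- zeta: at 20 h add catalyst, 100% of the amount charged, then wait 20 h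
- epsilon: change nothing and wait 20 h more
- eta: at 20 h take out 90% of the product then present, then wait 20 h
- delta: at 20 h add reagent, 50.0% of the amount charged, then wait 20 h

* product, in percent of the starting material first charged, at 20 h
* the option that brings most further product ("none" if no option brings more than 2 percentage points) (zeta / epsilon / eta / delta / none)
* product present, with what was taken out counted in, in percent of the starting material first charged, after epsilon
* product present, with what was taken out counted in, in percent of the starting material first charged, after eta

- product taken out counts as made
- the earlier runs were read with a standard deviation of 2 percentage points
- additions bring no volume worth counting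

The first chemist says the noon flask is simply using up its charges. On that view, the ratio of product to unreacted starting material grows in step with time. The ratio is 0.163 after 1.00 h and 0.351 after 2.00 h, about twice as much. So this chemist expects 76.5% at 20 h, and sees waiting as useful.

The second chemist points to the last noon reading. At 12.0 h the ratio should be 1.96, but it is 0.923. This chemist says the product goes back, and the flask comes to rest.

I side with the second and reckon for myself. Define the stopping quotient, the equilibrium constant, as c(product) / (c(starting material) · c(reagent)) at rest. If the last noon reading stands near rest, it holds 0.259 M of product, and the quotient reads 3.64 /M, with the scatter of that reading. Freeze it. Waiting and more catalyst then leave that rest where it is. Taking out product and letting the quotient return gives 64.5% counted. Adding reagent gives less, 61.4%.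

The forecast takes the second side: “A reversible approach to about 49 % fits well”. It gives 48.5% now, 49% after waiting and 63% after the take-out, and it names eta as best. My take-out figure is higher than its figure.

The flask gives 49.8% at 20 h and 49.9% after waiting. Added catalyst brings 0.092 percentage points, added reagent 14 points, and the take-out 16 points, reaching 66.1%. So eta is best, as forecast.

    starting material + reagent + catalyst ⇌ product + catalyst, rate k1*[starting material]*[reagent]*[catalyst] forward; the back reaction follows from the equilibrium constant (K = 4.10 /M, k = 670 /M²/h)

My 64.5% from 3.64 /M lies 1.6 points below the flask's figure. The first chemist's view fits the noon readings up to 2.00 h, with product at 26% there. The flask stops near 49.8% because of the back reaction: the same run without it reaches 78.5% at 20 h. On the neighbour charged with 0.21 M of reagent, 3.64 /M gives 23.4%. That neighbour gives 24.3%.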